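**Retrosynthetic overview**

- The strategy rests on C8 of the arylglycerol β-aryl ether. This methine carries one hydrogen, the ether oxygen O4' of ring B (the 2,6-dimethoxyphenoxy ring), the C9 hydroxymethyl carbon and the bond to the benzylic carbinol C7 on ring A (the 4-hydroxy-3-methoxyphenyl ring).
- C8–O4' and C7–C8 are disconnected together: C8 is the carbene carbon of ethyl diazoacetate (which also brings C9), taken up by the oxygen of 4-bromo-2,6-dimethoxyphenol and by the carbonyl carbon of vanillin acetate. This step sets C7 and C8.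
- The aryl–C(=O) bond of the hydroxyacetyl group on ring B is disconnected to an aryllithium (from the aryl bromide) and the Weinreb amide of silyl-protected glycolic acid.
- The rest is functional-group work: ester to the C9 alcohol, silyl protection of all hydroxyls, one global desilylation.
- No ring is formed; both benzene rings are bought.

Key step: step 1

Assumption: one antipode of the chiral phosphoric acid leads to the (2R,3R) ester; which one cannot be derived from precedent.

**Step 1**
Reactants: 1 ethyl diazoacetate; 2 4-bromo-2,6-dimethoxyphenol; 3 vanillin acetate (4-formyl-2-methoxyphenyl acetate)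
Product: 5 ethyl (2R,3R)-3-(4-acetoxy-3-methoxyphenyl)-2-(4-bromo-2,6-dimethoxyphenoxy)-3-hydroxypropanoate (erythro), via oxonium ylide 4 (not isolated)
Conditions: Rh2(OAc)4 (2 mol%), 3,3'-bis(2,4,6-triisopropylphenyl)-1,1'-binaphthyl-2,2'-diyl hydrogen phosphate (10 mol%, the enantiomer that gives the (2R,3R) ester), 4 Å MS, CH2Cl2, −20 °C; 1 (1.5 equiv) added over 2 h by syringe pump to 2 (1.0 equiv) and 3 (1.3 equiv)
Reagents that add atoms: none
Why: Proposed new method: Rh2(OAc)4, a carboxylate of divalent rhodium, should turn 1 into a metal carbene, the phenol oxygen of 2 should add to it to give oxonium ylide 4 (or its enol tautomer), and this carbon nucleophile should add to aldehyde 3, activated by hydrogen bonding to the phosphoric acid, before the 1,2-proton shift that would end in simple O–H insertion; C8–O4' and C7–C8 are thus made in a single step. The closest known reaction type is the aldol-type three-component coupling of aryl diazoacetates, alcohols and aldehydes under dirhodium carboxylate and chiral acid co-catalysis; what has not been shown is a diazoacetate lacking the aryl group together with a phenol as the O–H partner. No ring is closed. Both new stereocentres arise in the C–C bond formation inside the hydrogen-bonded assembly in which the acid holds the aldehyde on its O–H and the enol O–H on its P=O oxygen; this assembly is expected to fix the aldehyde face (C7, R) and the anti (erythro) relation (C8, R in the ester). The step needs aldehyde capture to be faster than the proton shift and than carbene dimerisation, which the electron-poor acetoxy aldehyde, the low stationary concentration of 1 and the low temperature are meant to secure. O-attack over attack at the arene is favoured because both ortho positions and the para position of 2 are substituted.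

**Step 2**
Reactants: 5 ethyl (2R,3R)-3-(4-acetoxy-3-methoxyphenyl)-2-(4-bromo-2,6-dimethoxyphenoxy)-3-hydroxypropanoate
Product: 6 (1R,2S)-2-(4-bromo-2,6-dimethoxyphenoxy)-1-(4-hydroxy-3-methoxyphenyl)propane-1,3-diol
Conditions: LiBH4 (3 equiv), THF, 0 °C → rt; sat. aq NH4Cl
Reagents that add atoms: none
Why: Ester reduction by a borohydride: LiBH4 should reduce the activated α-aryloxy ester to the C9 primary alcohol while the C7 oxygen is held as a borate (which disfavours retro-aldol cleavage), cleave the aryl acetate in the same operation, and leave the aryl bromide and both stereocentres untouched.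

**Step 3**
Reactants: 6 (1R,2S)-2-(4-bromo-2,6-dimethoxyphenoxy)-1-(4-hydroxy-3-methoxyphenyl)propane-1,3-diol
Product: 7 tert-butyl[4-[(1R,2S)-2-(4-bromo-2,6-dimethoxyphenoxy)-1,3-bis(tert-butyldimethylsilyloxy)propyl]-2-methoxyphenoxy]dimethylsilane (tris-silyl ether of 6)
Conditions: TBSOTf (3.6 equiv), 2,6-lutidine (5 equiv), CH2Cl2, 0 °C → rt
Reagents that add atoms: tert-butyldimethylsilyl trifluoromethanesulfonate (TBSOTf), CC(C)(C)[Si](C)(C)OS(=O)(=O)C(F)(F)F
Why: Silyl ether formation: the silyl triflate with a hindered pyridine base should silylate the phenol, the primary C9 alcohol and the hindered benzylic C7 alcohol without strong acid or base, so that no acidic proton is left for the organolithium step and C7 and C8 are not disturbed.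

**Step 4**
Reactants: 8 ethyl glycolate
Product: 9 ethyl 2-(tert-butyldimethylsilyloxy)acetate
Conditions: TBSCl, imidazole, CH2Cl2, rt
Reagents that add atoms: tert-butyldimethylsilyl chloride (TBSCl), CC(C)(C)[Si](C)(C)Cl
Why: Silyl ether formation on the primary alcohol of a hydroxy ester, a routine protection that leaves the ester untouched.

**Step 5**
Reactants: 9 ethyl 2-(tert-butyldimethylsilyloxy)acetate
Product: 10 2-(tert-butyldimethylsilyloxy)-N-methoxy-N-methylacetamide
Conditions: MeNHOMe·HCl, i-PrMgCl, THF, −20 → 0 °C; sat. aq NH4Cl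
Reagents that add atoms: N,O-dimethylhydroxylamine hydrochloride, CNOC.Cl
Why: Weinreb amide formation by aminolysis of the ester with the chloromagnesium amide made in the flask from the hydroxylamine salt and i-PrMgCl, a standard conversion of α-silyloxy esters that the silyl ether should survive at low temperature.

**Step 6**
Reactants: 7 tris-silyl aryl bromide; 10 2-(tert-butyldimethylsilyloxy)-N-methoxy-N-methylacetamide
Product: 13 1-[4-[(1R,2S)-1,3-bis(tert-butyldimethylsilyloxy)-1-[4-(tert-butyldimethylsilyloxy)-3-methoxyphenyl]propan-2-yl]oxy-3,5-dimethoxyphenyl]-2-(tert-butyldimethylsilyloxy)ethanone, via aryllithium 11 (not isolated), via lithium hemiaminal alkoxide 12 (not isolated)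
Conditions: n-BuLi (1.05 equiv), THF, −78 °C; then 10 (1.3 equiv), −78 → −40 °C; sat. aq NH4Cl
Reagents that add atoms: none
Why: Bromine–lithium exchange followed by Weinreb ketone synthesis: exchange on the electron-rich aryl bromide should be faster at −78 °C than deprotonation or attack at silicon, and aryllithium 11 should add to amide 10 to give the chelated adduct 12, which does not collapse before the quench, so the ketone appears only on work-up and a second addition is excluded; no stereocentre takes part.

**Step 7**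
Reactants: 13 tetrakis-silyl ketone
Product: 14 1-[4-[(1R,2S)-1,3-dihydroxy-1-(4-hydroxy-3-methoxyphenyl)propan-2-yl]oxy-3,5-dimethoxyphenyl]-2-hydroxyethanone (CNP0282675.1)
Conditions: Bu4NF (6 equiv), AcOH (6 equiv), THF, 0 °C → rt
Reagents that add atoms: none
Why: Fluoride-mediated cleavage of silyl ethers: fluoride buffered with acetic acid should remove the aryl, the two primary and the secondary silyl group in one operation in a near-neutral medium, so that neither phenoxide-driven loss of the C7 oxygen nor acid-induced ionisation at the benzylic carbinol can scramble C7, and the α-hydroxy ketone is not exposed to base.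

**Compound list**

1 | ethyl diazoacetate | CCOC(=O)C=[N+]=[N-] | starting material
2 | 4-bromo-2,6-dimethoxyphenol | COc1cc(Br)cc(OC)c1O | starting material
3 | vanillin acetate (4-formyl-2-methoxyphenyl acetate) | COc1cc(C=O)ccc1OC(C)=O | starting material
4 | oxonium ylide from the carbene of 1 and the oxygen of 2: ethyl 2-[(4-bromo-2,6-dimethoxyphenyl)oxonio]acetate C-ylide (not isolated) | CCOC(=O)[CH-][OH+]c1c(OC)cc(Br)cc1OC | intermediate
5 | ethyl (2R,3R)-3-(4-acetoxy-3-methoxyphenyl)-2-(4-bromo-2,6-dimethoxyphenoxy)-3-hydroxypropanoate (erythro) | COc1cc([C@@H](O)[C@H](C(=O)OCC)Oc2c(OC)cc(Br)cc2OC)ccc1OC(C)=O | intermediate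
6 | (1R,2S)-2-(4-bromo-2,6-dimethoxyphenoxy)-1-(4-hydroxy-3-methoxyphenyl)propane-1,3-diol | COc1cc([C@@H](O)[C@H](CO)Oc2c(OC)cc(Br)cc2OC)ccc1O | intermediate
7 | tert-butyl[4-[(1R,2S)-2-(4-bromo-2,6-dimethoxyphenoxy)-1,3-bis(tert-butyldimethylsilyloxy)propyl]-2-methoxyphenoxy]dimethylsilane | COc1cc([C@@H](O[Si](C)(C)C(C)(C)C)[C@H](CO[Si](C)(C)C(C)(C)C)Oc2c(OC)cc(Br)cc2OC)ccc1O[Si](C)(C)C(C)(C)C | intermediate
8 | ethyl glycolate (ethyl 2-hydroxyacetate) | CCOC(=O)CO | starting material
9 | ethyl 2-(tert-butyldimethylsilyloxy)acetate | CCOC(=O)CO[Si](C)(C)C(C)(C)C | intermediate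
10 | 2-(tert-butyldimethylsilyloxy)-N-methoxy-N-methylacetamide | CON(C)C(=O)CO[Si](C)(C)C(C)(C)C | intermediate
11 | [4-[(1R,2S)-1,3-bis(tert-butyldimethylsilyloxy)-1-[4-(tert-butyldimethylsilyloxy)-3-methoxyphenyl]propan-2-yl]oxy-3,5-dimethoxyphenyl]lithium (not isolated) | COc1cc([C@@H](O[Si](C)(C)C(C)(C)C)[C@H](CO[Si](C)(C)C(C)(C)C)Oc2c(OC)cc([Li])cc2OC)ccc1O[Si](C)(C)C(C)(C)C | intermediate
12 | lithium alkoxide of the N-methoxy-N-methyl hemiaminal formed from 11 and 10, (1R,2S) in the side chain, both configurations at the hemiaminal carbon (not isolated) | COc1cc([C@@H](O[Si](C)(C)C(C)(C)C)[C@H](CO[Si](C)(C)C(C)(C)C)Oc2c(OC)cc(C(O[Li])(N(C)OC)CO[Si](C)(C)C(C)(C)C)cc2OC)ccc1O[Si](C)(C)C(C)(C)C | intermediate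
13 | 1-[4-[(1R,2S)-1,3-bis(tert-butyldimethylsilyloxy)-1-[4-(tert-butyldimethylsilyloxy)-3-methoxyphenyl]propan-2-yl]oxy-3,5-dimethoxyphenyl]-2-(tert-butyldimethylsilyloxy)ethanone | COc1cc([C@@H](O[Si](C)(C)C(C)(C)C)[C@H](CO[Si](C)(C)C(C)(C)C)Oc2c(OC)cc(C(=O)CO[Si](C)(C)C(C)(C)C)cc2OC)ccc1O[Si](C)(C)C(C)(C)C | intermediate
14 | 1-[4-[(1R,2S)-1,3-dihydroxy-1-(4-hydroxy-3-methoxyphenyl)propan-2-yl]oxy-3,5-dimethoxyphenyl]-2-hydroxyethanone (erythro) | COc1cc([C@@H](O)[C@H](CO)Oc2c(OC)cc(C(=O)CO)cc2OC)ccc1O | target

**Step count**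

Total: 7 steps. Longest linear sequence: 5 steps (1, 2, 3, 6, 7); steps 4 and 5 form the side branch to amide 10.

**Steps most likely to fail**

Step 1 (the new three-component step). The 1,2-proton shift of ylide 4 may outrun addition to the aldehyde, so that only O–H insertion takes place. The carbene may also dimerise or add to the aldehyde oxygen, or the acid may fail to control the aldehyde face and the relative configuration. The fallback uses known chemistry, sets out from 2 and 3 and comes back at 5. Phenol 2 is O-alkylated with ethyl bromoacetate (BrCC(=O)OCC; K2CO3, acetone, reflux) to ethyl 2-(4-bromo-2,6-dimethoxyphenoxy)acetate F1, the same ester that the proton-shift pathway delivers. LiN(i-Pr)2 (LDA) and then Me3SiCl in THF at −78 °C should give the ketene silyl acetal F2. A Mukaiyama aldol addition of F2 to 3 (BF3·OEt2, CH2Cl2, −78 °C) should give the hydroxy ester as a mixture of stereoisomers F3. The erythro racemate is separated on silica and resolved by preparative HPLC on a chiral stationary phase; its (2R,3R) enantiomer is 5.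

Step 6. The aryllithium may be quenched by proton transfer from the α-position of amide 10 or from C7, the exchange may stay incomplete, or the lithium reagent may attack the aryl silyl ether. The fallback sets out from 7 and comes back at 14. Stille coupling of 7 with tributyl(1-ethoxyvinyl)stannane (CCCC[Sn](CCCC)(CCCC)C(=C)OCC; Pd(PPh3)4, a complex of zerovalent palladium, toluene, 100 °C) should give the aryl enol ether F4. OsO4 (catalytic) with N-methylmorpholine N-oxide in acetone–water dihydroxylates the enol ether, and the hemiketal loses ethanol to give the α-hydroxy ketone F5. The conditions of step 7 then remove the three silyl groups of F5 and give 14.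

Step 7. Cleavage of the hindered C7 silyl ether may stall under buffered fluoride. Forcing it with unbuffered fluoride would open phenoxide-driven loss of the C7 oxygen with epimerisation at C7, and base-induced degradation of the ketol. The fallback uses no fluoride, sets out from 6 and comes back at 14. The phenol of 6 is benzylated (BnBr, K2CO3, acetone) to the benzyl ether F6. The 1,3-diol is closed to the acetonide F7 (2,2-dimethoxypropane, pyridinium p-toluenesulfonate, acetone). Bromine–lithium exchange (n-BuLi, THF, −78 °C) and acylation with commercial 2-(benzyloxy)-N-methoxy-N-methylacetamide (CON(C)C(=O)COCc1ccccc1) should give the ketone F8. Aqueous acetic acid in THF at 40 °C hydrolyses the acetonide to the diol F9 while the phenol is still benzylated. Hydrogenolysis of both benzyl ethers (H2, Pd/C, EtOAc, rt) then gives 14 under neutral conditions.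

**Further compounds**

F1 | step 1 | ethyl 2-(4-bromo-2,6-dimethoxyphenoxy)acetate | CCOC(=O)COc1c(OC)cc(Br)cc1OC
F2 | step 1 | ethyl trimethylsilyl ketene acetal of F1, 1-ethoxy-1-(trimethylsilyloxy)-2-(4-bromo-2,6-dimethoxyphenoxy)ethene, both alkene geometries | CCOC(O[Si](C)(C)C)=COc1c(OC)cc(Br)cc1OC
F3 | step 1 | ethyl 3-(4-acetoxy-3-methoxyphenyl)-2-(4-bromo-2,6-dimethoxyphenoxy)-3-hydroxypropanoate, mixture of the four stereoisomers | COc1cc(C(O)C(C(=O)OCC)Oc2c(OC)cc(Br)cc2OC)ccc1OC(C)=O
F4 | step 6 | tert-butyl[4-[(1R,2S)-1,3-bis(tert-butyldimethylsilyloxy)-2-[4-(1-ethoxyvinyl)-2,6-dimethoxyphenoxy]propyl]-2-methoxyphenoxy]dimethylsilane | COc1cc([C@@H](O[Si](C)(C)C(C)(C)C)[C@H](CO[Si](C)(C)C(C)(C)C)Oc2c(OC)cc(C(=C)OCC)cc2OC)ccc1O[Si](C)(C)C(C)(C)C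
F5 | step 6 | 1-[4-[(1R,2S)-1,3-bis(tert-butyldimethylsilyloxy)-1-[4-(tert-butyldimethylsilyloxy)-3-methoxyphenyl]propan-2-yl]oxy-3,5-dimethoxyphenyl]-2-hydroxyethanone | COc1cc([C@@H](O[Si](C)(C)C(C)(C)C)[C@H](CO[Si](C)(C)C(C)(C)C)Oc2c(OC)cc(C(=O)CO)cc2OC)ccc1O[Si](C)(C)C(C)(C)C
F6 | step 7 | (1R,2S)-1-[4-(benzyloxy)-3-methoxyphenyl]-2-(4-bromo-2,6-dimethoxyphenoxy)propane-1,3-diol | COc1cc([C@@H](O)[C@H](CO)Oc2c(OC)cc(Br)cc2OC)ccc1OCc1ccccc1
F7 | step 7 | (4R,5S)-4-[4-(benzyloxy)-3-methoxyphenyl]-5-(4-bromo-2,6-dimethoxyphenoxy)-2,2-dimethyl-1,3-dioxane | COc1cc([C@H]2OC(C)(C)OC[C@@H]2Oc2c(OC)cc(Br)cc2OC)ccc1OCc1ccccc1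
F8 | step 7 | 2-(benzyloxy)-1-[4-[(4R,5S)-4-[4-(benzyloxy)-3-methoxyphenyl]-2,2-dimethyl-1,3-dioxan-5-yl]oxy-3,5-dimethoxyphenyl]ethanone | COc1cc([C@H]2OC(C)(C)OC[C@@H]2Oc2c(OC)cc(C(=O)COCc3ccccc3)cc2OC)ccc1OCc1ccccc1
F9 | step 7 | 2-(benzyloxy)-1-[4-[(1R,2S)-1-[4-(benzyloxy)-3-methoxyphenyl]-1,3-dihydroxypropan-2-yl]oxy-3,5-dimethoxyphenyl]ethanone | COc1cc([C@@H](O)[C@H](CO)Oc2c(OC)cc(C(=O)COCc3ccccc3)cc2OC)ccc1OCc1ccccc1
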